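The data were computed for an exercise, noise included.

The easiest thing to follow in these flasks is the solid: in both earlier runs it drops early, then falls steadily.

| flask | solid substrate | temperature | remark | time |
|---|---|---|---|---|
| gamma | 28 mM | 115 °C | run made earlier |  |
| beta | 44 mM | 126 °C | run made earlier |  |
| midnight | 20 mM | 130 °C |  | 4.0 d |
| winter | 20 mM | 110 °C |  | 4.0 d |
| dusk | 20 mM |  | at 110 °C until 50 h, from then on at 130 °C | 4.0 d |

| run | time / d | target / % | solid substrate / % |
|---|---|---|---|
| gamma | 2.50 | 17 | 49 |
| gamma | 5.00 | 27 | 29 |
| gamma | 8.00 | 39 | 10 |
| gamma | 10.0 | 39 | 1 |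
| beta | 1.25 | 11 | 70 |
| beta | 2.50 | 14 | 59 |
| beta | 4.00 | 20 | 48 |
| beta | 5.00 | 21 | 40 |

(scatter of a reading: 1.5 percentage points)

- percent here means solid substrate units held: one target counts as two
- solid substrate is a solid; its amount is given per volume of the solution
- at the start none of the solid substrate is in solution
- what has only dissolved of solid substrate counts as not reacted

- the best flask by amount of target, in percent of the solid substrate charged; "all alike" if 1.5 percentage points covers them all (midnight / winter / dusk / all alike)
- amount of target at the end, in percent of the solid substrate charged, midnight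
- amount of target at the end, in percent of the solid substrate charged, winter
- amount of target at the end, in percent of the solid substrate charged, dusk

I read a steady loss of 1.99 mM d⁻¹ in gamma and 3.52 mM d⁻¹ in beta. Run back to the start, these lines give early drops of 9.32 mM and 8.80 mM, nearly equal despite the different charges. I therefore take their mean, 9.06 mM, which is 45.3 % of a 20 mM charge. Carrying the rate geometrically in temperature gives 1.53 mM d⁻¹ at 110 °C and 4.33 mM d⁻¹ at 130 °C.

Integrating this zero-order loss, the solid fraction is one minus the early share minus the steady share, and it reaches zero at the clearing time 7.15 d, here for winter. That is later than 4.0 d, so I expect 24.1 % of winter's charge still solid at the end. By the same reckoning midnight clears at 2.52 d, and dusk at 3.87 d, just before the end. The target gained per solid lost reads 0.564 in gamma but 0.333 in beta, which is both hotter and more heavily charged, so I commit to dusk, which by this reckoning stays at 110 °C for its first 50 h and still clears before the end.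

The forecast differs, choosing winter with 30 % for midnight, 34.5 % for winter and 33 % for dusk, and taking winter as “about 84% consumed by 4 d”, where I have 75.9 % gone.

The flasks give 32.8 % for midnight, 29.0 % for winter and 38.1 % for dusk, so dusk is best.

    2 starting material ⇌ target (K = 180 L mol⁻¹, k = 0.620 L mol⁻¹ h⁻¹, Ea = 86.0 kJ mol⁻¹, ΔH = −33.0 kJ mol⁻¹)
    solid substrate ⇌ starting material, rate k2*(cs2 - [starting material]) while solid is left; crystals form when [starting material] > cs2 (solubility = 8.30 mM, k = 0.400 h⁻¹)
    starting material + target → side product (k = 0.310 L mol⁻¹ h⁻¹, Ea = 96.0 kJ mol⁻¹)
    (constants at 110 °C)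

Winter, for which I reckoned a clearing time of 7.15 d, ends with 24.9 % still solid, against my 24.1 %. Dusk, reckoned to clear at 3.87 d, ends with 0 % solid. For the neighbouring flask, winter with 80 mM of solid, the same drop and rate give a clearing time of 46.4 d and 81.0 % solid at the end. That flask ends with 81.2 % solid and 7.25 % target.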